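**Assumption:** "geranyl" means the (2E)-3,7-dimethylocta-2,6-dienyl group shown in the SMILES, and a one-pot, two-stage operation without isolation counts as one step.

## Retrosynthetic overview

1. Target 8 ⇒ C2–aryl bond: enantioselective dearomative conjugate arylation of 8-geranyl-7-hydroxychromone (6) with 4-hydroxyphenylboronic acid (7). This last step sets the only stereocentre, with no protecting groups.
2. Chromone 6 ⇒ one-carbon annulation (C2) of 3-geranyl-2,4-dihydroxyacetophenone (3) through an enaminone.
3. Ketone 3 ⇒ C3-geranylation of resacetophenone (1) with geranyl bromide (2).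
4. Ring order: the A ring (from 1) and B ring (from 7) are bought as aromatics; the C ring is built as an aromatic γ-pyranone and then dearomatised in the stereodefining step.

## Route

**Step 1**
Reactants: 1, 2,4-dihydroxyacetophenone (resacetophenone); 2, geranyl bromide [(2E)-1-bromo-3,7-dimethylocta-2,6-diene]
Product: 3, 1-{3-[(2E)-3,7-dimethylocta-2,6-dien-1-yl]-2,4-dihydroxyphenyl}ethan-1-one
Conditions: 1 (1.5 equiv), 10% aq KOH, 2 (1.0 equiv), 0 °C → rt, 16 h; then cold 1 M HCl to pH ~5; SiO2 chromatography. Expect roughly 25–35%; the 5-C- and 4-O-geranyl isomers are separated and excess 1 is recovered.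
Reagents that add atoms: geranyl bromide, CC(C)=CCC/C(C)=C/CBr
Why: Phenoxide C-alkylation (SN2 at the primary allylic bromide, E-alkene retained) in water, where hydrogen bonding to the phenoxide oxygens suppresses O-alkylation and C3, flanked by both oxygens, is the most nucleophilic carbon.

**Step 2**
Reactants: 3; 4, Bredereck's reagent [tert-butoxybis(dimethylamino)methane]
Product: 6, 8-[(2E)-3,7-dimethylocta-2,6-dien-1-yl]-7-hydroxy-4H-chromen-4-one, formed via the non-isolated enaminone 5, (2E)-3-(dimethylamino)-1-{3-[(2E)-geranyl]-2,4-dihydroxyphenyl}prop-2-en-1-one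
Conditions: 4 (3 equiv), PhMe, 70 °C, 3 h; evaporate; then 2 M aq HCl–THF (1:3), rt → 40 °C, 1–2 h (one pot)
Reagents that add atoms: Bredereck's reagent, CN(C)C(OC(C)(C)C)N(C)C (supplies the C2 carbon)
Why: Aminomethylenation of the aryl methyl ketone to the enaminone, then acid-promoted 6-endo addition of the 2-OH and loss of Me2NH (enaminone chromone synthesis); the reagent cannot O-methylate the acidic 4-OH as DMF-DMA can, and dilute acid near rt should not cyclise the ortho-geranyl phenol to a chroman.

**Step 3 (key step)**
Reactants: 6; 7, 4-hydroxyphenylboronic acid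
Product: 8, (2S)-8-[(2E)-3,7-dimethylocta-2,6-dien-1-yl]-7-hydroxy-2-(4-hydroxyphenyl)-2,3-dihydro-4H-chromen-4-one (target)
Conditions: Pd(OCOCF3)2 (10 mol%), (R)-t-BuPyOx [(R)-4-tert-butyl-2-(pyridin-2-yl)-4,5-dihydrooxazole] (12 mol%), NH4PF6 (30 mol%), H2O (5 equiv), 7 (2.5 equiv), ClCH2CH2Cl, N2, 40 °C, 24 h; neutral SiO2 chromatography with no base contact
Reagents that add atoms: 4-hydroxyphenylboronic acid, OB(O)c1ccc(O)cc1 (water supplies only H)
Why: Pd(II)/pyridine-oxazoline asymmetric conjugate addition of an arylboronic acid (transmetalation, enantiodetermining syn-arylpalladation of C2=C3, protonolysis of the Pd enolate by water) dearomatises the γ-pyranone and sets C2; by analogy with this catalyst's known facial preference on cyclic enones the (R)-ligand should deliver the aryl to the C2 Re face to give (2S) (sense to be confirmed by CD, see below), and the non-basic medium keeps both phenols neutral and prevents ring-opening racemisation of the product.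

## Compound list

1 | 2,4-dihydroxyacetophenone | CC(=O)c1ccc(O)cc1O | starting material
2 | geranyl bromide | CC(C)=CCC/C(C)=C/CBr | starting material
3 | 3-geranyl-2,4-dihydroxyacetophenone | CC(C)=CCC/C(C)=C/Cc1c(O)ccc(C(C)=O)c1O | intermediate
4 | Bredereck's reagent, tert-butoxybis(dimethylamino)methane | CN(C)C(OC(C)(C)C)N(C)C | starting material (C1 reagent)
5 | (E)-enaminone of 3 | CC(C)=CCC/C(C)=C/Cc1c(O)ccc(C(=O)/C=C/N(C)C)c1O | intermediate (not isolated)
6 | 8-geranyl-7-hydroxy-4H-chromen-4-one | CC(C)=CCC/C(C)=C/Cc1c(O)ccc2c1OC=CC2=O | intermediate
7 | 4-hydroxyphenylboronic acid | OB(O)c1ccc(O)cc1 | starting material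
8 | (2S)-7,4'-dihydroxy-8-geranylflavanone | CC(C)=CCC/C(C)=C/Cc1c(O)ccc2c1O[C@H](c1ccc(O)cc1)CC2=O | target

## Step count and risks

Total steps: 3 (three isolated products; 4 if the two stages of step 2 are counted separately). Longest linear sequence: 3, from compound 1.

Steps most likely to fail, in order:

1. **Step 3.** The free ortho-geranyl phenol may undergo Wacker-type oxypalladation or reduce the Pd(II) catalyst; the electron-rich 7-hydroxychromone may add slowly; and 7 may protodeboronate. The sense of induction is inferred by analogy with cyclic enones and must be checked by CD (2S-flavanones: positive Cotton effect near 330 nm, negative near 290 nm); use the (S)-ligand if it is reversed.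
   Fallback: protect 6 as its 7-O-TBS ether and run a Rh(I)/chiral diene (or bisphosphine) 1,4-addition with 4-(TBSO)phenylboronic acid, then buffered desilylation (TBAF/AcOH or HF·pyridine). Rh(I) does not engage phenols or isolated alkenes in Wacker chemistry. This costs two extra steps.

2. **Step 1.** C3 versus C5 versus O-alkylation and over-alkylation make this low-yielding.
   Fallback: a regiospecific directed-metalation sequence. 1,3-Bis(MOMO)benzene is lithiated at C2 and geranylated; a second ortho-lithiation at C4 is quenched with N-methoxy-N-methylacetamide; mild HCl/MeOH removes the MOM groups to give 3.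

3. **Step 2.** The free phenols may slow aminomethylenation, or the acid stage may cyclise the geranyl chain to a chroman.
   Fallback: Claisen condensation of 3 with ethyl formate (NaH, THF) to the 2-hydroxychroman-4-one, then mild dehydration (catalytic acid, or MsCl/Et3N) to 6.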